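**Retrosynthetic overview**
1. The C13=C14 enoate comes from a methyl ketone (Horner–Wadsworth–Emmons); the C6 and C8 hydroxyls come from a ring B C7=C8 enone with a C6 ketone (epoxidation, then dissolving-metal reduction).
2. Ring A is closed by the C1–C10 bond: a C1 radical on the gem-dimethyl arm at C5 adds 6-endo to C10 of a ring B enone. This is the only ring-forming step.
3. Enabling feature: in ring B the oxygen-bearing C6 is joined through C5 to the quaternary C10, so a C6 ketone conjugated with C5=C10 makes C10 the radical acceptor and keeps the ring-fusion atom C5 epimerizable.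
4. Ring B is bought as (S)-pulegone: its isopropylidene carbon becomes C4 (allyl conjugate addition), C9 is alkylated, and MeLi addition plus oxidative 1,3-transposition brings in C20 and moves the carbonyl from C10 to C6.
5. Stereochemical relay: bought C8 methyl centre → C9 (alkylation) → C10 and C5 (key step) → C6 and the re-made C8 carbinol. Ring order: B (bought), then A.

Key step: step 7

Remark: locants C1–C20 are those of the labdane skeleton (ring A = C1–C5 and C10, ring B = C5–C10, chain C11–C16, methyl carbons C17–C20); (S)-(−)-pulegone and bromo ketal 5 are taken as catalogue chemicals.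

**Route**

Step 1
Reactants: 1 (S)-(−)-pulegone; 2 allylmagnesium bromide
Product: 3 trimethyl{[(5S)-5-methyl-2-(2-methylpent-4-en-2-yl)cyclohex-1-en-1-yl]oxy}silane
Conditions: CuBr·SMe2, Me3SiCl, THF, −78 °C; Et3N quench
Reagents that add atoms: chlorotrimethylsilane, C[Si](C)(C)Cl
Why: Allylcopper formed in the flask should add 1,4 to the s-cis exocyclic enone at the isopropylidene carbon (copper-mediated conjugate addition accelerated by Me3SiCl), which creates the quaternary gem-dimethyl carbon C4 and traps the enolate regiospecifically as the tetrasubstituted silyl enol ether, leaving the C8 centre untouched.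

Step 2
Reactants: 3 silyl enol ether
Product: 4 (5S)-5-methyl-2-(2-methylpent-4-en-2-yl)cyclohex-2-en-1-one
Conditions: Pd(OAc)2, MeCN, rt
Reagents that add atoms: none
Why: Saegusa–Ito oxidation, in which the palladium enolate has β-hydrogens only on the ring CH2 (C4 is quaternary), so β-hydride elimination should give the 2-substituted cyclohex-2-enone as a single regioisomer.

Step 3
Reactants: 4 enone; 5 2-(2-bromoethyl)-2-methyl-1,3-dioxolane
Product: 7 (5S,6R)-5-methyl-6-[2-(2-methyl-1,3-dioxolan-2-yl)ethyl]-2-(2-methylpent-4-en-2-yl)cyclohex-2-en-1-one, via lithium dienolate 6 (not isolated)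
Conditions: LiN(iPr)2, THF, −78 °C; then 5, DMPU, −78 to −20 °C
Reagents that add atoms: none
Why: Kinetic α′-deprotonation gives the cross-conjugated lithium dienolate, and its SN2 alkylation should place the chain on C9 anti to the adjacent C8 methyl (the trans isomer, which is also the thermodynamic one).

Step 4
Reactants: 7 alkylated enone
Product: 8 (5S,6R)-1,5-dimethyl-6-[2-(2-methyl-1,3-dioxolan-2-yl)ethyl]-2-(2-methylpent-4-en-2-yl)cyclohex-2-en-1-ol (both C1 epimers)
Conditions: MeLi, Et2O, −78 to 0 °C
Reagents that add atoms: methyllithium, [Li]C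
Why: 1,2-Addition of methyllithium to the enone carbonyl installs the future angular methyl C20, and the configuration of the new carbinol carbon does not matter because it becomes sp2 in step 6.

Step 5
Reactants: 8 tertiary allylic alcohol
Product: 10 (5S,6R)-2-(5-iodo-2-methylpentan-2-yl)-1,5-dimethyl-6-[2-(2-methyl-1,3-dioxolan-2-yl)ethyl]cyclohex-2-en-1-ol, via B-alkyl-9-BBN adduct 9 (not isolated)
Conditions: 9-BBN, THF, 0 °C to rt; then I2, NaOMe, MeOH, 0 °C
Reagents that add atoms: iodine, II
Why: Hydroboration–iodination, in which 9-BBN should take the monosubstituted terminal alkene anti-Markovnikov far faster than the hindered trisubstituted ring alkene, and base-induced iodinolysis of the primary B–C bond gives the primary iodide.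

Step 6
Reactants: 10 iodo carbinol
Product: 11 (4R,5S)-2-(5-iodo-2-methylpentan-2-yl)-3,5-dimethyl-4-[2-(2-methyl-1,3-dioxolan-2-yl)ethyl]cyclohex-2-en-1-one
Conditions: pyridinium chlorochromate [C5H5NH][CrO3Cl], NaOAc, 4 Å molecular sieves, CH2Cl2, rt
Reagents that add atoms: none
Why: Babler–Dauben oxidative 1,3-transposition, in which the tertiary allylic chromate ester shifts [3,3] to the secondary ring position and is oxidized there, so the carbonyl lands on C6 and the methyl-bearing C10 becomes the β-carbon of the enone.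

Step 7
Reactants: 11 iodo enone
Product: 13 (3S,4R,4aS,8aR)-3,4a,8,8-tetramethyl-4-[2-(2-methyl-1,3-dioxolan-2-yl)ethyl]octahydronaphthalen-1(2H)-one, via kinetic decalone mixture 12 (not isolated)
Conditions: Bu3SnH (slow addition), AIBN, PhH, 80 °C, high dilution; then DBU, rt
Reagents that add atoms: none
Why: The tributylstannyl radical abstracts iodine to give the primary C1 radical, which adds to C10, the β-carbon of the C6(=O)–C5=C10 enone, and the tertiary α-keto radical at C5 then takes hydrogen from Bu3SnH before DBU equilibrates C5. The closest known reaction type is the tin hydride-mediated radical conjugate cyclization of ω-iodoalkyl enones. Ring A closes in the 6-endo-trig mode, since the 5-exo alternative would bond C1 to C5 beside the quaternary C4 and leave an unstabilized radical, against both polarity and sterics. C10 is controlled by the C9 side chain, which A(1,2) strain against the C10 methyl holds pseudoaxial so that C1 should bond to the opposite face (C1 trans to the chain, methyl cis to it), and C5 is set thermodynamically as the trans-decalone by enolization next to the C6 ketone. The step needs ring closure to outrun reduction of the primary radical, secured by slow stannane addition at high dilution and by the Thorpe–Ingold effect of the C4 gem-dimethyl group, and it needs facial selectivity at C10, secured by the C9 stereocentre.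

Step 8
Reactants: 13 trans-decalone
Product: 14 (4R,4aS,8aR)-3,4a,8,8-tetramethyl-4-[2-(2-methyl-1,3-dioxolan-2-yl)ethyl]-4a,5,6,7,8,8a-hexahydronaphthalen-1(4H)-one
Conditions: IBX, DMSO, 70 °C
Reagents that add atoms: none
Why: IBX dehydrogenation through the enol can only introduce the C7=C8 double bond, because C5 has no β-hydrogen (C4 and C10 are quaternary), and it erases the sacrificial C8 stereocentre.

Step 9
Reactants: 14 enone
Product: 15 epoxy ketone: the C7–C8 epoxide of 14 with the oxygen on the face opposite the angular C10 methyl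
Conditions: 30% H2O2, NaOH, MeOH, 0 °C
Reagents that add atoms: hydrogen peroxide, OO
Why: Weitz–Scheffer nucleophilic epoxidation, in which hydroperoxide should add to C8 from the face opposite the 1,3-syn-axial C10 methyl, so the C8 oxygen ends trans to that methyl and cis to H9.

Step 10
Reactants: 15 epoxy ketone
Product: 17 (1R,3S,4S,4aR,8aR)-3,4a,8,8-tetramethyl-4-[2-(2-methyl-1,3-dioxolan-2-yl)ethyl]decahydronaphthalene-1,3-diol, via hydroxy ketone 16 (not isolated)
Conditions: Li, NH3(l)/THF, −78 °C; then EtOH, −78 to −33 °C; NH4Cl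
Reagents that add atoms: none
Why: Dissolving-metal reduction should cleave the Cα–O bond of the α,β-epoxy ketone (C8–O is kept) and then reduce the C6 ketone through its ketyl to the thermodynamically preferred equatorial alcohol, the epimer that hydride reagents would not give with this ketone flanked by two axial methyl groups.

Step 11
Reactants: 17 diol ketal
Product: 18 4-[(1S,2S,4R,4aR,8aR)-2,4-dihydroxy-2,5,5,8a-tetramethyldecahydronaphthalen-1-yl]butan-2-one
Conditions: AcOH/THF/H2O, 40 °C
Reagents that add atoms: water, O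
Why: Mild acid-catalysed acetal hydrolysis frees the methyl ketone under conditions that should not dehydrate the tertiary alcohol.

Step 12
Reactants: 18 hydroxy ketone; 19 trimethyl phosphonoacetate
Product: 20 methyl (2E)-5-[(1S,2S,4R,4aR,8aR)-2,4-dihydroxy-2,5,5,8a-tetramethyldecahydronaphthalen-1-yl]-3-methylpent-2-enoate
Conditions: NaH (excess), THF, 0 °C to reflux
Reagents that add atoms: none
Why: Horner–Wadsworth–Emmons olefination of the methyl ketone should give the trisubstituted enoate with the E isomer favoured (ester trans to the longer branch), the minor Z isomer being removed by chromatography.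

**Compound list**
1 | (S)-(−)-pulegone, (5S)-5-methyl-2-(propan-2-ylidene)cyclohexan-1-one | C[C@H]1CCC(=C(C)C)C(=O)C1 | starting material
2 | allylmagnesium bromide | C=CC[Mg]Br | starting material
3 | trimethyl{[(5S)-5-methyl-2-(2-methylpent-4-en-2-yl)cyclohex-1-en-1-yl]oxy}silane | C[C@H]1CCC(C(C)(C)CC=C)=C(O[Si](C)(C)C)C1 | intermediate
4 | (5S)-5-methyl-2-(2-methylpent-4-en-2-yl)cyclohex-2-en-1-one | C[C@H]1CC=C(C(C)(C)CC=C)C(=O)C1 | intermediate
5 | 2-(2-bromoethyl)-2-methyl-1,3-dioxolane | CC1(CCBr)OCCO1 | starting material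
6 | lithium (3S)-3-methyl-6-(2-methylpent-4-en-2-yl)cyclohexa-1,5-dien-1-olate | C[C@H]1CC=C(C(C)(C)CC=C)C(O[Li])=C1 | intermediate (not isolated)
7 | (5S,6R)-5-methyl-6-[2-(2-methyl-1,3-dioxolan-2-yl)ethyl]-2-(2-methylpent-4-en-2-yl)cyclohex-2-en-1-one | CC1(OCCO1)CC[C@H]2C(=O)C(C(C)(C)CC=C)=CC[C@@H]2C | intermediate
8 | (5S,6R)-1,5-dimethyl-6-[2-(2-methyl-1,3-dioxolan-2-yl)ethyl]-2-(2-methylpent-4-en-2-yl)cyclohex-2-en-1-ol, both C1 epimers | CC1(OCCO1)CC[C@H]2C(C)(O)C(C(C)(C)CC=C)=CC[C@@H]2C | intermediate
9 | B-alkyl-9-borabicyclo[3.3.1]nonane adduct of 8 (boron on the terminal carbon of the arm) | CC1(OCCO1)CC[C@H]2C(C)(O)C(C(C)(C)CCCB3C4CCCC3CCC4)=CC[C@@H]2C | intermediate (not isolated)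
10 | (5S,6R)-2-(5-iodo-2-methylpentan-2-yl)-1,5-dimethyl-6-[2-(2-methyl-1,3-dioxolan-2-yl)ethyl]cyclohex-2-en-1-ol | CC1(OCCO1)CC[C@H]2C(C)(O)C(C(C)(C)CCCI)=CC[C@@H]2C | intermediate
11 | (4R,5S)-2-(5-iodo-2-methylpentan-2-yl)-3,5-dimethyl-4-[2-(2-methyl-1,3-dioxolan-2-yl)ethyl]cyclohex-2-en-1-one | CC1(OCCO1)CC[C@H]2C(C)=C(C(C)(C)CCCI)C(=O)C[C@@H]2C | intermediate
12 | (3S,4R,4aS)-3,4a,8,8-tetramethyl-4-[2-(2-methyl-1,3-dioxolan-2-yl)ethyl]octahydronaphthalen-1(2H)-one, both ring-fusion (C8a) epimers | CC1(OCCO1)CC[C@H]2[C@]3(C)CCCC(C)(C)C3C(=O)C[C@@H]2C | intermediate (not isolated)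
13 | (3S,4R,4aS,8aR)-3,4a,8,8-tetramethyl-4-[2-(2-methyl-1,3-dioxolan-2-yl)ethyl]octahydronaphthalen-1(2H)-one (trans-fused) | CC1(OCCO1)CC[C@H]2[C@]3(C)CCCC(C)(C)[C@H]3C(=O)C[C@@H]2C | intermediate
14 | (4R,4aS,8aR)-3,4a,8,8-tetramethyl-4-[2-(2-methyl-1,3-dioxolan-2-yl)ethyl]-4a,5,6,7,8,8a-hexahydronaphthalen-1(4H)-one | CC1(OCCO1)CC[C@H]2[C@]3(C)CCCC(C)(C)[C@H]3C(=O)C=C2C | intermediate
15 | C7–C8 epoxide of 14, oxygen trans to the angular methyl | CC1(OCCO1)CC[C@H]2[C@]3(C)CCCC(C)(C)[C@H]3C(=O)[C@@H]4O[C@]24C | intermediate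
16 | (3S,4S,4aS,8aR)-3-hydroxy-3,4a,8,8-tetramethyl-4-[2-(2-methyl-1,3-dioxolan-2-yl)ethyl]octahydronaphthalen-1(2H)-one | CC1(OCCO1)CC[C@H]2[C@]3(C)CCCC(C)(C)[C@H]3C(=O)C[C@]2(C)O | intermediate (not isolated)
17 | (1R,3S,4S,4aR,8aR)-3,4a,8,8-tetramethyl-4-[2-(2-methyl-1,3-dioxolan-2-yl)ethyl]decahydronaphthalene-1,3-diol | CC1(OCCO1)CC[C@H]2[C@]3(C)CCCC(C)(C)[C@H]3[C@H](O)C[C@]2(C)O | intermediate
18 | 4-[(1S,2S,4R,4aR,8aR)-2,4-dihydroxy-2,5,5,8a-tetramethyldecahydronaphthalen-1-yl]butan-2-one | CC(=O)CC[C@H]1[C@]2(C)CCCC(C)(C)[C@H]2[C@H](O)C[C@]1(C)O | intermediate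
19 | trimethyl phosphonoacetate | COC(=O)CP(=O)(OC)OC | starting material
20 | methyl (2E)-5-[(1S,2S,4R,4aR,8aR)-2,4-dihydroxy-2,5,5,8a-tetramethyldecahydronaphthalen-1-yl]-3-methylpent-2-enoate | COC(=O)/C=C(\C)CC[C@H]1[C@]2(C)CCCC(C)(C)[C@H]2[C@H](O)C[C@]1(C)O | target

**Step count and risks**
Total steps: 12. Longest linear sequence: 12 steps, from 1.

Step 7 (most at risk). The primary C1 radical may be reduced before it cyclizes. Facial selectivity at C10 may also be poor, because the C8 methyl is trans to the C9 chain and so pseudoaxial in the same reactive conformer, where it lies syn to the incoming carbon. The fallback is an anionic ring closure under thermodynamic control. It sets out from 11: NaNO2 in DMF should give the primary nitroalkane F1. DBU in MeCN should deprotonate only the nitroalkane and close ring A by a reversible intramolecular nitro-Michael addition (6-endo-trig), funnelling to the all-equatorial trans-fused nitro decalone F2. Radical denitration with Bu3SnH and AIBN in toluene at 110 °C comes back to 13.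

Step 3. The SN2 reaction of the unactivated bromide may be slow, which lets proton exchange between enolate and product cause polyalkylation and loss of regiocontrol. The fallback replaces alkylation by conjugate addition. It sets out from 4: LiN(iPr)2 then Me3SiCl gives the silyl dienol ether F3. Mukaiyama–Michael addition to but-3-en-2-one (TiCl4, CH2Cl2, −78 °C) should give the diketone F4 with the new chain again trans to the C8 methyl. Chemoselective ketalization of its unhindered saturated methyl ketone (ethane-1,2-diol, pyridinium p-toluenesulfonate, benzene, reflux) comes back to 7.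

Step 12. Olefination of a methyl ketone whose two branches differ little in size may give low E/Z selectivity. The fallback is a stereospecific alkyne carbometalation. It sets out from 17: tBuMe2SiOTf and 2,6-lutidine give the bis-silyl ether F5. AcOH/THF/H2O frees the methyl ketone F6. LiN(iPr)2, ClP(O)(OEt)2, then more LiN(iPr)2 give the terminal alkyne F7 through the enol phosphate. Syn-carboalumination with Me3Al and catalytic Cp2ZrCl2, followed by ClCO2Me, gives the E-enoate F8. HF·pyridine removes both silyl groups and comes back to 20.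

**Further compounds**
F1 | step 7 | (4R,5S)-3,5-dimethyl-4-[2-(2-methyl-1,3-dioxolan-2-yl)ethyl]-2-(2-methyl-5-nitropentan-2-yl)cyclohex-2-en-1-one | CC1(OCCO1)CC[C@H]2C(C)=C(C(C)(C)CCC[N+](=O)[O-])C(=O)C[C@@H]2C
F2 | step 7 | nitro derivative of 13 carrying NO2 on the ring A carbon next to the angular methyl carbon (labdane C1), either epimer | CC1(OCCO1)CC[C@H]2[C@]3(C)C([N+](=O)[O-])CCC(C)(C)[C@H]3C(=O)C[C@@H]2C
F3 | step 3 | trimethyl{[(3S)-3-methyl-6-(2-methylpent-4-en-2-yl)cyclohexa-1,5-dien-1-yl]oxy}silane | C[C@H]1CC=C(C(C)(C)CC=C)C(O[Si](C)(C)C)=C1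
F4 | step 3 | (5S,6R)-5-methyl-2-(2-methylpent-4-en-2-yl)-6-(3-oxobutyl)cyclohex-2-en-1-one | CC(=O)CC[C@H]1C(=O)C(C(C)(C)CC=C)=CC[C@@H]1C
F5 | step 12 | bis(tert-butyldimethylsilyl) ether of 17 | CC1(OCCO1)CC[C@H]2[C@]3(C)CCCC(C)(C)[C@H]3[C@H](O[Si](C)(C)C(C)(C)C)C[C@]2(C)O[Si](C)(C)C(C)(C)C
F6 | step 12 | bis(tert-butyldimethylsilyl) ether of 18 | CC(=O)CC[C@H]1[C@]2(C)CCCC(C)(C)[C@H]2[C@H](O[Si](C)(C)C(C)(C)C)C[C@]1(C)O[Si](C)(C)C(C)(C)C
F7 | step 12 | terminal alkyne: the bis(tert-butyldimethylsilyl) ether of the diol core carrying a but-3-yn-1-yl chain in place of the 3-oxobutyl chain | C#CCC[C@H]1[C@]2(C)CCCC(C)(C)[C@H]2[C@H](O[Si](C)(C)C(C)(C)C)C[C@]1(C)O[Si](C)(C)C(C)(C)C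
F8 | step 12 | bis(tert-butyldimethylsilyl) ether of 20 | COC(=O)/C=C(\C)CC[C@H]1[C@]2(C)CCCC(C)(C)[C@H]2[C@H](O[Si](C)(C)C(C)(C)C)C[C@]1(C)O[Si](C)(C)C(C)(C)C
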